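Its constants are invented; what happens was integrated by code.

The hour per turn of the catalyst is the unit for reading these flasks: 2.8 mM of free catalyst faces 0.50 M of starting material, so each catalyst molecule must go round its cycle 179 times to convert the whole charge.

| setting | dawn | noon | midnight | spring |
|---|---|---|---|---|
| starting material | 0.50 M | 0.50 M (fed, over 7.50 h) | 0.50 M | 0.50 M |
| partner | 1.50 M | 1.50 M | 1.50 M | 1.50 M |
| free catalyst | 2.8 mM | 2.8 mM | 2.8 mM | 2.8 mM |
| time | 15 h | 15 h |  |  |
| remark | a closed flask charged with all of it at once and left for 15 h | a stirred flask in which starting material is dosed at a steady rate over 7.50 h without added volume, worked up at 15 h | a single well-mixed tank run continuously and read at steady state, 150 h in it on average | one stirred flow tank at steady state, fed with the mixture as stated, mean residence time 15 h |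

    catalyst intermediate C ⇌ by-product + catalyst intermediate D (K1 = 0.20 M, k1 = 200 h⁻¹)
    catalyst intermediate D ⇌ catalyst intermediate E (K2 = 99, k2 = 19 h⁻¹)
    catalyst intermediate E → free catalyst + product (k3 = 34 h⁻¹)
    partner + catalyst intermediate B ⇌ catalyst intermediate C (K4 = 0.27 L mol⁻¹, k4 = 200 L mol⁻¹ h⁻¹)
    starting material + free catalyst ⇌ catalyst intermediate A (K5 = 3.0 L mol⁻¹, k5 = 630 L mol⁻¹ h⁻¹)
    catalyst intermediate A → catalyst intermediate B (k6 = 29 h⁻¹)

1. order of the set-ups by the amount of product at the outlet or at the end, in percent of the starting material put in, highest first (dawn / noon / midnight / spring)
2. amount of product at the outlet or at the end, in percent of the starting material put in, dawn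
3. amount of product at the outlet or at the end, in percent of the starting material put in, noon
4. amount of product at the outlet or at the end, in percent of the starting material put in, midnight
5. amount of product at the outlet or at the end, in percent of the starting material put in, spring

- the stated concentrations are those of everything mixed, before any reaction; amounts are the same in each set-up
- the feed brings no volume worth counting
- run time (dawn): 15 h

Free catalyst binds starting material to give intermediate A, which becomes B. B takes up partner to give C, C sheds by-product to give D, D becomes E, and E releases product and free catalyst. These forms are short-lived, with half-lives of 1.2 min for E and 2.2 min for D (forward step alone), far shorter than the 15 h of a run, so each form can be taken as quasi-steady.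

The time of a turn is then a sum of waits. A, C, D and E each wait the reciprocal of their forward constant, together 0.122 h. Free catalyst waits for starting material, and A falls back 7.24 times per forward passage, so this wait comes to 0.0262 h at the charge. B waits for partner in the same way, with C falling back 3.70 times per shedding, which gives 0.0157 h. The sum, 0.163 h, is the turnover time T at the charge, the mean time one catalyst molecule needs for one round of the cycle; the rate of product formation is the catalyst concentration divided by T.

By-product lengthens T. It carries D back to C, and D returns 52.6 L mol⁻¹ times c(by-product) per turn, each return costing a further stay in C and B of 0.0173 h. With both reagents held at charge, T = 0.163 h·(1 + c(by-product)/c*), where c* is 0.179 M, the by-product concentration at which the added time equals T at the charge, and c(by-product) is taken equal to c(product).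

A tank runs at its outlet T, so c(product)·T equals catalyst concentration times residence time. For spring this quadratic gives 0.143 M, or 28.6%, and by-product then adds 0.130 h to T. Dawn integrates the same T over its run and reaches 0.173 M, or 34.6%, higher than spring. Both figures hold the reagents at charge, which understates T, so they lean high. For midnight the quadratic returns 0.595 M, which is more than the 0.50 M charged, so the short form ends there; the reckoning puts midnight highest, below the whole charge, without a figure. Noon opens from nil starting material, and the wait of free catalyst scales inversely with c(starting material), reaching 0.0524 h at 0.250 M, longer than at the charge, so the reckoning, without a figure, sets noon below dawn and leaves its place against spring open.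

The forecast gives 33% for dawn, 30% for noon, 89% for midnight and 27% for spring, ranked midnight > dawn > noon > spring, with by-product “pushing intermediate D back through C to B”.

The simulation gives midnight > dawn > noon > spring: 33.2% for dawn, 30.3% for noon, 89.5% for midnight and 27.0% for spring, with 72.5% of the starting material left at the spring outlet. With the reagents now counted, that spring outlet puts T at 0.307 h, which allows 48.9 turns in the mean residence time of 15 h. At the midnight outlet the same sum comes to 0.924 h, 5.67 times T at the charge, which allows 162 turns on average in 150 h.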